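The readings are calculated with constants of no real substance, and the scatter is random.

Two questions put these flasks in order: how much of the charge has gone in by the asked time, and what parts the flasks that are level on that.

| flask | substrate | free enzyme | temperature | remark | time |
|---|---|---|---|---|---|
| alpha | 0.050 M (in portions, 4) | 0.0044 mol% | 0 °C | run made earlier; portions every 2.0 min |  |
| theta | 0.050 M (in portions, 4) | 0.016 mol% | 11 °C | run made earlier; portions every 2.0 min |  |
| beta | 0.047 M (in portions, 4) | 0.0041 mol% | 0 °C | run made earlier; portions every 2.0 min |  |
| winter | 0.15 M (in portions, 4) | 0.012 mol% | 5 °C | the portions of substrate follow each other after 2.0 min, the first at the start | 8.0 min |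
| midnight | 0.050 M (in portions, 4) | 0.0041 mol% | 5 °C | the portions of substrate follow each other after 2.0 min, the first at the start | 8.0 min |
| spring | 0.050 M (in portions, 4) | 0.003 mol% | 5 °C | the portions of substrate follow each other after 8.0 min, the first at the start | 8.0 min |
| dusk | 0.015 M (in portions, 4) | 0.012 mol% | 5 °C | the portions of substrate follow each other after 2.0 min, the first at the start | 8.0 min |
| summer | 0.10 M (in portions, 4) | 0.0041 mol% | 5 °C | the portions of substrate follow each other after 2.0 min, the first at the start | 8.0 min |

| run | time / min | product / % | substrate / % |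
|---|---|---|---|
| alpha | 0.667 | 10 | 15 |
| alpha | 1.00 | 12 | 11 |
| alpha | 1.33 | 18 | 11 |
| alpha | 2.50 | 35 | 13 |
| alpha | 3.00 | 38 | 14 |
| alpha | 5.00 | 60 | 14 |
| alpha | 8.00 | 90 | 8 |
| theta | 0.667 | 21 | 8 |
| theta | 1.00 | 18 | 4 |
| theta | 1.33 | 20 | 6 |
| theta | 2.50 | 36 | 14 |
| theta | 3.00 | 41 | 13 |
| theta | 5.00 | 57 | 16 |
| theta | 8.00 | 88 | 13 |
| beta | 0.667 | 9 | 16 |
| beta | 1.33 | 15 | 14 |
| beta | 2.50 | 36 | 15 |
| beta | 4.00 | 39 | 12 |
| beta | 8.00 | 89 | 9 |

(scatter of a reading: 2 percentage points)

- reactions considered so far: 2 free enzyme -> spent catalyst; free enzyme -> unfolded enzyme; substrate + free enzyme -> product + free enzyme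
- percentages count the whole charge, also what has not yet gone in

- the flasks put in order of amount of product, in percent of the substrate charged, best first, at 8.0 min (winter / midnight / spring / dusk / summer)
- the amount of product, in percent of the substrate charged of the flask you put first, at 8.0 min
- the amount of product, in percent of the substrate charged of the flask you put last, at 8.0 min

We take the feed first. In spring the interval 8.0 min equals the asked time 8.0 min, so one of 4 portions has gone in, which gives 25.0 %. This is the admitted share S: the portions in before a time, divided by the number of portions, and so the ceiling on product plus substrate in percent of the charge. The alpha readings respect this count, for at 2.50 min product and substrate read 48.0 % against 50.0 % for two portions. The other flasks reach S = 100 %, so spring has the lower ceiling.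

Is that ceiling low enough to put spring last? Alpha read 90 % of product at 8.00 min, so spring's S is 0.278 of that reading, and we expect spring last, under S. How far under S it ends we leave open, because alpha still read 8 % of substrate at that time.

The other four share S, so S does not part them. Theta, with 3.64 times alpha's loading and at 11 °C against 0 °C, read 88 % against 90 % at 8.00 min, so these runs give us no ground for ranking by enzyme. We rank the four by their charge of substrate instead, as a judgement that the runs do not test, since their charges lie between 0.047 M and 0.050 M. We commit to winter, summer, midnight, dusk, spring, with winter close to its ceiling.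

The forecast gives winter > summer > midnight > dusk > spring, with 95 % for the first and 24.7 % for the last, saying of spring that “it is capped near 25%”.

The flasks give winter > summer > midnight > dusk > spring, with 97.5 % for winter and 20.2 % for spring. Spring's product and substrate at 8.00 min add up to 25.0 %, its S of 25.0 %, with 4.82 % still standing as substrate, and 91 % of its turnover lay behind it at 4.00 min. A neighbouring flask, spring with 0.030 M of substrate, keeps the same S of 25.0 %, and there product 15.5 % and substrate 9.53 % add up to 25.0 %.

    2 free enzyme → spent catalyst (k = 370 M⁻¹ s⁻¹, Ea = 40.0 kJ mol⁻¹)
    free enzyme → unfolded enzyme (k = 4.70 × 10⁻⁴ s⁻¹, Ea = 196 kJ mol⁻¹)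
    substrate + free enzyme → product + free enzyme, rate k3*[substrate]^2.5*[free enzyme]/(1 + ([substrate]/Kh3)^2.5) (0.0930 M, k = 9.80 × 10⁶ M⁻²·⁵ s⁻¹, Ea = 8.00 kJ mol⁻¹)
    (constants at 5 °C)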